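**Plan**
- Retrosynthesis: the acrylic acid is cut back to a terminal alkyne on C2 (C–CO2H bond), then O1–C2 of the 3,6-dihydro-2H-pyran is opened, then C4=C5 (olefination), the bond from the C5 carbon to the homofarnesyl chain (alkylation) and C2–C3 (allyl addition to an ynal).
- Enabling feature: ring carbon C2 carries O1 and the sp2 carbon of the acrylate, which can be carried as C≡CH; C2 is then a propargylic ether carbon that a copper allenylidene can flatten and rebuild.
- Forward: farnesyl bromide is homologated by one carbon to homofarnesyl iodide, which alkylates a Still–Gennari phosphonate; 3-(trimethylsilyl)propynal and allylmagnesium bromide give the C2–C3 aldehyde; a Z-olefination joins the chains; the only ring closes in step 13; the alkyne then becomes the acrylic acid.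
- Stereochemistry: both E alkenes come with farnesyl bromide, the Z C4=C5 alkene from the Still–Gennari step, and C2 (R) from a chiral pybox–copper catalyst acting on a racemic propargylic ester.

Key step: step 13

Assumption: the sense of induction of a pybox–copper allenylidene on this new substrate cannot be assigned in advance; it is to be established in the first trial, and whichever enantiomer of Ph-pybox favours the 2R ether is taken.
Abbreviation: homofarnesyl = (3E,7E)-4,8,12-trimethyltrideca-3,7,11-trien-1-yl. Ring numbering: O1, C2 (stereocentre), C3, C4=C5, C6.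

**Route**

Step 1
Reactants: 1 (2E,6E)-farnesyl bromide; 2 thioanisole
Product: 4 homofarnesyl phenyl sulfide, via (phenylthio)methyllithium 3 (not isolated)
Conditions: 2, n-BuLi, DABCO, THF, 0 °C; then 1, −78 °C → rt
Reagents that add atoms: none
Why: Lithiated thioanisole is a soft primary carbanion that should displace the allylic bromide of 1 at C1 by SN2 alkylation without allylic transposition or loss of the 2E geometry, adding the one carbon that turns the farnesyl into the homofarnesyl chain.

Step 2
Reactants: 4 homofarnesyl phenyl sulfide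
Product: 6 homofarnesyl iodide [(3E,7E)-1-iodo-4,8,12-trimethyltrideca-3,7,11-triene], via methylphenylsulfonium iodide 5 (not isolated)
Conditions: MeI (excess), NaI, DMF, 75 °C
Reagents that add atoms: iodomethane, CI; sodium iodide, [Na+].[I-]
Why: S-Methylation gives sulfonium salt 5, from which iodide displaces thioanisole at the primary carbon (SN2 on a sulfonium salt, a sulfide-to-iodide exchange), under neutral conditions that should leave the three trisubstituted alkenes alone.

Step 3
Reactants: 6 homofarnesyl iodide; 7 methyl bis(2,2,2-trifluoroethyl)phosphonoacetate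
Product: 8 rac-methyl 2-[bis(2,2,2-trifluoroethoxy)phosphoryl]-4-homofarnesylbutanoate, that is methyl (5E,9E)-2-[bis(2,2,2-trifluoroethoxy)phosphoryl]-6,10,14-trimethylpentadeca-5,9,13-trienoate
Conditions: 7 (excess), NaH, DMF, 0 °C; then 6, rt → 50 °C
Reagents that add atoms: none
Why: The sodium enolate of the phosphonoacetate should be C-alkylated by the unhindered primary iodide in DMF (malonate-type enolate alkylation), an excess of 7 holding back double alkylation, and the racemic α-centre it creates disappears in step 7.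

Step 4
Reactants: 9 3-(trimethylsilyl)propynal; 10 allylmagnesium bromide
Product: 11 rac-1-(trimethylsilyl)hex-5-en-1-yn-3-ol
Conditions: THF, −78 → 0 °C; aq. NH4Cl
Reagents that add atoms: none
Why: Grignard 1,2-addition of the allyl nucleophile to the unhindered ynal is fast at low temperature and gives the secondary propargylic alcohol as a racemate, which suffices because C2 is made planar again in step 13.

Step 5
Reactants: 11 rac-1-(trimethylsilyl)hex-5-en-1-yn-3-ol
Product: 12 rac-tert-butyldimethyl{[1-(trimethylsilyl)hex-5-en-1-yn-3-yl]oxy}silane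
Conditions: TBSCl, imidazole, DMF, rt
Reagents that add atoms: tert-butyldimethylsilyl chloride, CC(C)(C)[Si](C)(C)Cl
Why: Imidazole-promoted silylation of the secondary alcohol (standard TBS protection) masks the future C2 oxygen against ozone, amide base and hydride.

Step 6
Reactants: 12 rac-tert-butyldimethyl{[1-(trimethylsilyl)hex-5-en-1-yn-3-yl]oxy}silane
Product: 14 rac-3-[(tert-butyldimethylsilyl)oxy]-5-(trimethylsilyl)pent-4-ynal, via secondary ozonide 13 (not isolated)
Conditions: O3, CH2Cl2, −78 °C (Sudan III end point); then PPh3, −78 °C → rt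
Reagents that add atoms: ozone, [O-][O+]=O
Why: Ozonolysis with reductive work-up cleaves the terminal alkene well before the silyl-capped alkyne when the ozone feed is stopped at the indicator end point, and phosphine reduction of ozonide 13 gives the β-silyloxy aldehyde under neutral conditions.

Step 7
Reactants: 14 rac-3-[(tert-butyldimethylsilyl)oxy]-5-(trimethylsilyl)pent-4-ynal; 8 rac-α-homofarnesyl phosphonate
Product: 15 rac-methyl (2Z)-5-[(tert-butyldimethylsilyl)oxy]-2-homofarnesyl-7-(trimethylsilyl)hept-2-en-6-ynoate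
Conditions: 8, KHMDS, 18-crown-6, THF, −78 °C; then 14, −78 °C
Reagents that add atoms: none
Why: Still–Gennari olefination: with the electron-poor trifluoroethyl phosphonate and a crown-ether-separated potassium counter-ion the kinetic adduct collapses before it can equilibrate, so the ester should end up cis to the C3 methylene (Z), which is the C4=C5 geometry the ring closure needs, and at −78 °C the stabilised anion should not eliminate the β-silyloxy group of 14.

Step 8
Reactants: 15 rac-Z-enoate
Product: 16 rac-(2Z)-5-[(tert-butyldimethylsilyl)oxy]-2-homofarnesyl-7-(trimethylsilyl)hept-2-en-6-yn-1-ol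
Conditions: DIBAL-H, CH2Cl2, −78 °C; Rochelle salt
Reagents that add atoms: none
Why: DIBAL-H 1,2-reduction of the conjugated ester gives the allylic alcohol (the future C6–O1 unit) without touching the alkene geometry, the silyl ether or the silylalkyne.

Step 9
Reactants: 16 rac-allylic alcohol
Product: 17 rac-(2Z)-2-homofarnesylhept-2-en-6-yne-1,5-diol
Conditions: TBAF, THF, 0 °C → rt; aq. NH4Cl
Reagents that add atoms: none
Why: Fluoride-mediated desilylation cleaves both the O–Si bond of the TBS ether and the C–Si bond of the alkynylsilane in one operation, exposing the propargylic hydroxyl and the terminal alkyne that the copper chemistry requires.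

Step 10
Reactants: 17 rac-diol
Product: 18 rac-(5Z)-7-[(triethylsilyl)oxy]-6-homofarnesylhept-5-en-1-yn-3-ol
Conditions: TESCl (1.05 equiv), imidazole, CH2Cl2, −78 °C
Reagents that add atoms: chlorotriethylsilane, CC[Si](Cl)(CC)CC
Why: Selective monosilylation: with one equivalent of TESCl at −78 °C the unhindered primary allylic hydroxyl should react well ahead of the secondary propargylic one, which stays free for acylation.

Step 11
Reactants: 18 rac-mono-TES ether
Product: 19 rac-(5Z)-7-[(triethylsilyl)oxy]-6-homofarnesylhept-5-en-1-yn-3-yl pentafluorobenzoate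
Conditions: C6F5COCl, Et3N, DMAP (cat.), CH2Cl2, 0 °C
Reagents that add atoms: pentafluorobenzoyl chloride, O=C(Cl)c1c(F)c(F)c(F)c(F)c1F
Why: DMAP-catalysed acylation (nucleophilic acyl substitution with the acid chloride) converts the remaining secondary hydroxyl into the pentafluorobenzoate, the leaving group that alkyl-substituted propargylic carbons need for copper-assisted ionisation.

Step 12
Reactants: 19 rac-TES-protected pentafluorobenzoate
Product: 20 rac-(5Z)-7-hydroxy-6-homofarnesylhept-5-en-1-yn-3-yl pentafluorobenzoate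
Conditions: HF·pyridine, pyridine, THF, 0 °C
Reagents that add atoms: none
Why: Pyridine-buffered HF cleaves the primary triethylsilyl ether through Si–F bond formation (fluoride desilylation) under non-basic conditions free of nucleophilic alcohols, so the activated ester should neither be cleaved nor migrate to the freed C6 hydroxyl.

Step 13
Reactants: 20 rac-(5Z)-7-hydroxy-6-homofarnesylhept-5-en-1-yn-3-yl pentafluorobenzoate
Product: 21 (2R)-2-ethynyl-5-homofarnesyl-3,6-dihydro-2H-pyran
Conditions: Cu(OTf)·½C6H6 (10 mol %), Ph-pybox (12 mol %; enantiomer chosen for the 2R configuration of 21), i-Pr2NEt (1.5 equiv), CH2Cl2 (0.02 M), −20 °C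
Reagents that add atoms: none
Why: Proposed new method: copper(I)–pybox binds the terminal alkyne of 20, the amine gives the copper acetylide, loss of pentafluorobenzoate leaves a copper allenylidene in which C2 is planar so that both enantiomers of 20 merge, the C6 hydroxyl adds to C2, and protonolysis of the new copper acetylide releases 21 and the catalyst. The closest known reaction type is the copper–pybox-catalysed enantioselective propargylic etherification and amination of racemic propargylic esters, established intermolecularly with alcohols, intramolecularly with amines and for alkyl-substituted pentafluorobenzoates with amines, but not as an intramolecular O-closure on an alkyl-substituted ester. The 3,6-dihydro-2H-pyran closes by 6-exo-trig attack of O1 on the trigonal C2, the cumulated Cu=C=C unit staying outside the ring. The new C2 stereocentre is set by the chiral pybox on copper, which shields one face of the planar C2, so the configuration is under catalyst control and independent of the starting ester. The step needs ring closure to beat loss of a C3 proton (conjugated enyne), intermolecular etherification and acyl shift; the Z C4=C5 alkene, which holds the CH2OH group within bonding distance of C2, together with dilution, a non-nucleophilic solvent and a hindered base, should secure that.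

Step 14
Reactants: 21 (2R)-2-ethynyl-5-homofarnesyl-3,6-dihydro-2H-pyran
Product: 22 methyl 2-[(2R)-5-homofarnesyl-3,6-dihydro-2H-pyran-2-yl]prop-2-enoate
Conditions: Pd(OAc)2 (2 mol %), 2-(diphenylphosphino)pyridine (40 mol %), MsOH (20 mol %), CO (10 bar), MeOH/THF, 45 °C
Reagents that add atoms: carbon monoxide, [C-]#[O+]; methanol, CO
Why: Palladium-catalysed hydroalkoxycarbonylation of a terminal alkyne with the 2-pyridylphosphine ligand is branched-selective (ester on the internal carbon, Markovnikov sense) and far faster for alkynes than for trisubstituted alkenes, the acid is buffered as the pyridinium salt of the excess ligand, and C2 is not involved so its configuration should be kept.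

Step 15
Reactants: 22 methyl 2-[(2R)-5-homofarnesyl-3,6-dihydro-2H-pyran-2-yl]prop-2-enoate
Product: 23 2-[(2R)-5-homofarnesyl-3,6-dihydro-2H-pyran-2-yl]prop-2-enoic acid (target)
Conditions: LiOH, THF/H2O, 0 °C → rt; then dil. HCl to pH 3–4, 0 °C
Reagents that add atoms: lithium hydroxide, [Li+].[OH-]
Why: Saponification (BAc2 hydrolysis) of the methyl ester with LiOH at low temperature should outrun conjugate addition to the 2-substituted acrylate, the C2–H is not acidified by the cross-conjugated carboxylate so the stereocentre should survive, and cold, mild acidification spares the polyene.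

**Compound list**

1 | (2E,6E)-farnesyl bromide | BrC/C=C(\C)CC/C=C(\C)CCC=C(C)C | starting material
2 | thioanisole (methyl phenyl sulfide) | CSc1ccccc1 | starting material
3 | (phenylthio)methyllithium | [Li]CSc1ccccc1 | intermediate
4 | homofarnesyl phenyl sulfide, {[(3E,7E)-4,8,12-trimethyltrideca-3,7,11-trien-1-yl]sulfanyl}benzene | c1ccccc1SCC/C=C(\C)CC/C=C(\C)CCC=C(C)C | intermediate
5 | methyl(phenyl)(homofarnesyl)sulfonium iodide | C[S+](CC/C=C(\C)CC/C=C(\C)CCC=C(C)C)c1ccccc1.[I-] | intermediate
6 | homofarnesyl iodide, (3E,7E)-1-iodo-4,8,12-trimethyltrideca-3,7,11-triene | ICC/C=C(\C)CC/C=C(\C)CCC=C(C)C | intermediate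
7 | methyl bis(2,2,2-trifluoroethyl)phosphonoacetate | COC(=O)CP(=O)(OCC(F)(F)F)OCC(F)(F)F | starting material
8 | rac-methyl (5E,9E)-2-[bis(2,2,2-trifluoroethoxy)phosphoryl]-6,10,14-trimethylpentadeca-5,9,13-trienoate | COC(=O)C(CC/C=C(\C)CC/C=C(\C)CCC=C(C)C)P(=O)(OCC(F)(F)F)OCC(F)(F)F | intermediate
9 | 3-(trimethylsilyl)propynal | C[Si](C)(C)C#CC=O | starting material
10 | allylmagnesium bromide | C=CC[Mg]Br | starting material
11 | rac-1-(trimethylsilyl)hex-5-en-1-yn-3-ol | C[Si](C)(C)C#CC(O)CC=C | intermediate
12 | rac-tert-butyldimethyl{[1-(trimethylsilyl)hex-5-en-1-yn-3-yl]oxy}silane | C[Si](C)(C)C#CC(O[Si](C)(C)C(C)(C)C)CC=C | intermediate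
13 | secondary ozonide of 12, 3-substituted 1,2,4-trioxolane (diastereomer mixture) | C[Si](C)(C)C#CC(O[Si](C)(C)C(C)(C)C)CC1OCOO1 | intermediate
14 | rac-3-[(tert-butyldimethylsilyl)oxy]-5-(trimethylsilyl)pent-4-ynal | C[Si](C)(C)C#CC(O[Si](C)(C)C(C)(C)C)CC=O | intermediate
15 | rac-methyl (2Z)-5-[(tert-butyldimethylsilyl)oxy]-2-homofarnesyl-7-(trimethylsilyl)hept-2-en-6-ynoate | C[Si](C)(C)C#CC(O[Si](C)(C)C(C)(C)C)C/C=C(\C(=O)OC)CC/C=C(\C)CC/C=C(\C)CCC=C(C)C | intermediate
16 | rac-(2Z)-5-[(tert-butyldimethylsilyl)oxy]-2-homofarnesyl-7-(trimethylsilyl)hept-2-en-6-yn-1-ol | C[Si](C)(C)C#CC(O[Si](C)(C)C(C)(C)C)C/C=C(\CO)CC/C=C(\C)CC/C=C(\C)CCC=C(C)C | intermediate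
17 | rac-(2Z)-2-homofarnesylhept-2-en-6-yne-1,5-diol | C#CC(O)C/C=C(\CO)CC/C=C(\C)CC/C=C(\C)CCC=C(C)C | intermediate
18 | rac-(5Z)-7-[(triethylsilyl)oxy]-6-homofarnesylhept-5-en-1-yn-3-ol | C#CC(O)C/C=C(\CO[Si](CC)(CC)CC)CC/C=C(\C)CC/C=C(\C)CCC=C(C)C | intermediate
19 | rac-(5Z)-7-[(triethylsilyl)oxy]-6-homofarnesylhept-5-en-1-yn-3-yl pentafluorobenzoate | C#CC(OC(=O)c1c(F)c(F)c(F)c(F)c1F)C/C=C(\CO[Si](CC)(CC)CC)CC/C=C(\C)CC/C=C(\C)CCC=C(C)C | intermediate
20 | rac-(5Z)-7-hydroxy-6-homofarnesylhept-5-en-1-yn-3-yl pentafluorobenzoate | C#CC(OC(=O)c1c(F)c(F)c(F)c(F)c1F)C/C=C(\CO)CC/C=C(\C)CC/C=C(\C)CCC=C(C)C | intermediate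
21 | (2R)-2-ethynyl-5-[(3E,7E)-4,8,12-trimethyltrideca-3,7,11-trien-1-yl]-3,6-dihydro-2H-pyran | C#C[C@H]1CC=C(CC/C=C(\C)CC/C=C(\C)CCC=C(C)C)CO1 | intermediate
22 | methyl 2-[(2R)-5-[(3E,7E)-4,8,12-trimethyltrideca-3,7,11-trien-1-yl]-3,6-dihydro-2H-pyran-2-yl]prop-2-enoate | COC(=O)C(=C)[C@H]1CC=C(CC/C=C(\C)CC/C=C(\C)CCC=C(C)C)CO1 | intermediate
23 | 2-[(2R)-5-[(3E,7E)-4,8,12-trimethyltrideca-3,7,11-trien-1-yl]-3,6-dihydro-2H-pyran-2-yl]prop-2-enoic acid | C=C(C(=O)O)[C@H]1CC=C(CC/C=C(\C)CC/C=C(\C)CCC=C(C)C)CO1 | target

**Step count and risks**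

Total step count: 15. Longest linear sequence: 12 steps (steps 1–3 then 7–15; equally steps 4–6 then 7–15).

Steps most likely to fail:

1. Step 13 (copper allenylidene ring closure). After ionisation the allenylidene may lose a C3 proton and drain into a conjugated enyne faster than the hydroxyl closes the ring. The ligand may also discriminate poorly between the two faces of planar C2, and the activated acyl group may shift to the primary hydroxyl under the amine. The fallback sets out from aldehyde 9 and bromide 1 and returns at alkyne 21; it fixes C2 by a reagent-controlled allylboration and closes the ring at C4=C5 instead. Brown allylation of 9 with B-allyldiisopinocampheylborane derived from (−)-α-pinene (Et2O, −78 °C, then NaOH/H2O2; the antipode chosen to deliver R) should give (R)-1-(trimethylsilyl)hex-5-en-1-yn-3-ol F1. In parallel, 2-methylprop-2-en-1-ol is doubly lithiated (n-BuLi, TMEDA) to lithium 2-(lithiomethyl)prop-2-en-1-olate F2, which is alkylated by 1 to (5E,9E)-6,10,14-trimethyl-2-methylidenepentadeca-5,9,13-trien-1-ol F3. Appel bromination (CBr4, PPh3, CH2Cl2, 0 °C) gives (5E,9E)-2-(bromomethyl)-6,10,14-trimethylpentadeca-1,5,9,13-tetraene F4. Williamson etherification of F1 with F4 (NaH, THF, 0 °C) gives (R)-trimethyl(3-{[(5E,9E)-6,10,14-trimethyl-2-methylidenepentadeca-5,9,13-trien-1-yl]oxy}hex-5-en-1-yn-1-yl)silane F5. Ring-closing metathesis (second-generation Grubbs catalyst, CH2Cl2, 40 °C) forms C4=C5 and gives (2R)-5-homofarnesyl-2-[(trimethylsilyl)ethynyl]-3,6-dihydro-2H-pyran F6, and K2CO3 in MeOH removes the silyl cap to reach 21.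

2. Step 14 (branched methoxycarbonylation). Regiocontrol may erode towards the linear ester, palladium hydride may isomerise alkenes, or the acid may help palladium ionise the allylic C6–O1 bond. The fallback sets out from 21 and returns at 22; it fixes the regiochemistry in a separate hydrometalation. Mo(CO)3(CNt-Bu)3-catalysed hydrostannation of 21 with Bu3SnH (THF, 55 °C), which is α-selective for propargylic ethers, should give tributyl{1-[(2R)-5-homofarnesyl-3,6-dihydro-2H-pyran-2-yl]ethenyl}stannane F7. Iododestannylation (I2, CH2Cl2, 0 °C) gives (2R)-5-homofarnesyl-2-(1-iodoethenyl)-3,6-dihydro-2H-pyran F8, and acid-free carbonylation of the vinyl iodide (Pd(PPh3)4, CO 1 atm, MeOH, Et3N, DMF, 50 °C) gives 22.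

3. Step 3 (alkylation of the fluorinated phosphonoacetate). C-Alkylation of the weakly nucleophilic enolate may be slow, so that E2 loss of HI from the iodide and double alkylation take over. The fallback sets out from aldehyde 14 and iodide 6 and returns at enoate 15; it attaches the chain by cross-coupling after the alkene is in place. Dibromo-olefination of 14 (CBr4, PPh3, Zn, CH2Cl2, 0 °C) gives rac-tert-butyl{[6,6-dibromo-1-(trimethylsilyl)hex-5-en-1-yn-3-yl]oxy}dimethylsilane F9. Zinc insertion into 6 (Zn dust, LiCl, THF) gives homofarnesylzinc iodide F10. Trans-selective Negishi mono-coupling of F9 with F10 (PdCl2(DPEphos), THF, 0 °C → rt) replaces the bromine trans to the C3 chain and gives rac-tert-butyl{[(5Z,9E,13E)-6-bromo-10,14,18-trimethyl-1-(trimethylsilyl)nonadeca-5,9,13,17-tetraen-1-yn-3-yl]oxy}dimethylsilane F11. Palladium-catalysed methoxycarbonylation of the remaining alkenyl bromide with retention (Pd(dppf)Cl2, CO, MeOH, Et3N, 70 °C) gives 15.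

Further compounds
F1 | step 13 | (R)-1-(trimethylsilyl)hex-5-en-1-yn-3-ol | C[Si](C)(C)C#C[C@H](O)CC=C
F2 | step 13 | lithium 2-(lithiomethyl)prop-2-en-1-olate | [Li]CC(=C)CO[Li]
F3 | step 13 | (5E,9E)-6,10,14-trimethyl-2-methylidenepentadeca-5,9,13-trien-1-ol | OCC(=C)CC/C=C(\C)CC/C=C(\C)CCC=C(C)C
F4 | step 13 | (5E,9E)-2-(bromomethyl)-6,10,14-trimethylpentadeca-1,5,9,13-tetraene | BrCC(=C)CC/C=C(\C)CC/C=C(\C)CCC=C(C)C
F5 | step 13 | (R)-trimethyl(3-{[(5E,9E)-6,10,14-trimethyl-2-methylidenepentadeca-5,9,13-trien-1-yl]oxy}hex-5-en-1-yn-1-yl)silane | C[Si](C)(C)C#C[C@H](OCC(=C)CC/C=C(\C)CC/C=C(\C)CCC=C(C)C)CC=C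
F6 | step 13 | (2R)-5-[(3E,7E)-4,8,12-trimethyltrideca-3,7,11-trien-1-yl]-2-[(trimethylsilyl)ethynyl]-3,6-dihydro-2H-pyran | C[Si](C)(C)C#C[C@H]1CC=C(CC/C=C(\C)CC/C=C(\C)CCC=C(C)C)CO1
F7 | step 14 | tributyl{1-[(2R)-5-[(3E,7E)-4,8,12-trimethyltrideca-3,7,11-trien-1-yl]-3,6-dihydro-2H-pyran-2-yl]ethenyl}stannane | C=C([Sn](CCCC)(CCCC)CCCC)[C@H]1CC=C(CC/C=C(\C)CC/C=C(\C)CCC=C(C)C)CO1
F8 | step 14 | (2R)-2-(1-iodoethenyl)-5-[(3E,7E)-4,8,12-trimethyltrideca-3,7,11-trien-1-yl]-3,6-dihydro-2H-pyran | C=C(I)[C@H]1CC=C(CC/C=C(\C)CC/C=C(\C)CCC=C(C)C)CO1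
F9 | step 3 | rac-tert-butyl{[6,6-dibromo-1-(trimethylsilyl)hex-5-en-1-yn-3-yl]oxy}dimethylsilane | C[Si](C)(C)C#CC(O[Si](C)(C)C(C)(C)C)CC=C(Br)Br
F10 | step 3 | homofarnesylzinc iodide | I[Zn]CC/C=C(\C)CC/C=C(\C)CCC=C(C)C
F11 | step 3 | rac-tert-butyl{[(5Z,9E,13E)-6-bromo-10,14,18-trimethyl-1-(trimethylsilyl)nonadeca-5,9,13,17-tetraen-1-yn-3-yl]oxy}dimethylsilane | C[Si](C)(C)C#CC(O[Si](C)(C)C(C)(C)C)C/C=C(\Br)CC/C=C(\C)CC/C=C(\C)CCC=C(C)C
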